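**Retrosynthetic overview**
1. Target ⇒ acetylation, desilylation and ketal hydrolysis of a 6α-silyloxy-3-ketal aryl ether ⇒ Mitsunobu C11–O bond between umbelliferone and a drim-7-en-11-ol.
2. C9 stereocentre and C11 alcohol ⇒ α-face hydroboration of a 7,9(11)-diene ⇒ Peterson methylenation of an 8-methyl-7-en-9-one ⇒ Stille methylation, α-iodination and Saegusa oxidation of a C9 ketone.
3. 5α-H and 6α-O ⇒ α-face hydroboration of a 4,4-dimethyl-Δ5-octalin ⇒ gem-dimethylation of the bicyclic enone.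
4. Enantiopure bicycle ⇒ ketoreductase reduction of (S)-Wieland–Miescher ketone ⇒ L-proline-catalysed aldol cyclisation of the achiral triketone from 2-methylcyclohexane-1,3-dione and methyl vinyl ketone.
5. Ring order: ring B comes in as the dione ring, ring A is closed by the proline annulation, the coumarin bicycle is bought intact and attached at step 17.

Assumption: the SMILES is read as the (1S,4S,4aR,8aR) compound (5α-H, 6α-OAc, 9β-CH2OAr, 10β-CH3), and a commercial ketoreductase with the selectivity known for yeast reductases toward (S)-Wieland–Miescher ketone is taken as available.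

Numbering used: drimane numbering of the decalin. Ring A is C1–C5 and C10 (C3 oxygenated, C4 gem-dimethyl); ring B is C5–C10; C10 carries the angular methyl (β); C11 is the carbon on C9; C12 is the methyl on C8; α is the face opposite the C10 methyl.

**Step 1**
Reactants: 1 2-methylcyclohexane-1,3-dione; 2 methyl vinyl ketone
Product: 3 2-methyl-2-(3-oxobutyl)cyclohexane-1,3-dione
Conditions: H2O, AcOH (cat.), hydroquinone (cat.), 75 °C
Reagents that add atoms: none
Why: Michael addition of the acidic 1,3-dione to the enone gives the achiral (prochiral) triketone.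

**Step 2**
Reactants: 3 2-methyl-2-(3-oxobutyl)cyclohexane-1,3-dione
Product: 4 (S)-Wieland–Miescher ketone
Conditions: L-proline (5 mol%), DMSO, 35 °C
Reagents that add atoms: none
Why: Hajos–Parrish–Eder–Sauer–Wiechert reaction, in which the proline enamine of the side-chain ketone attacks one of the two enantiotopic ring carbonyls through an acid-directed chair transition state and dehydration closes ring A, setting C10 as S (about 70% ee, raised in step 3).

**Step 3**
Reactants: 4 (S)-Wieland–Miescher ketone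
Product: 5 (4aS,5S)-5-hydroxy-4a-methyl-4,4a,5,6,7,8-hexahydronaphthalen-2(3H)-one
Conditions: ketoreductase (NADPH-dependent alcohol dehydrogenase, Prelog-selective), NADP+ (cat.), iPrOH, phosphate buffer pH 7, 30 °C
Reagents that add atoms: none
Why: Enzymatic carbonyl reduction in which the ketoreductase accepts only the saturated C9 carbonyl of the (S)-ketone and delivers hydride to its α face, giving the 9β (S) alcohol as a single stereoisomer while the minor (R)-ketone stays unreduced and is removed by chromatography.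

**Step 4**
Reactants: 5 (4aS,5S)-5-hydroxy-4a-methyl-4,4a,5,6,7,8-hexahydronaphthalen-2(3H)-one
Product: 6 (4aS,5S)-5-benzyloxy-4a-methyl-4,4a,5,6,7,8-hexahydronaphthalen-2(3H)-one
Conditions: BnOC(=NH)CCl3, TfOH (cat.), CH2Cl2/cyclohexane, 0 °C → rt
Reagents that add atoms: benzyl 2,2,2-trichloroacetimidate, N=C(OCc1ccccc1)C(Cl)(Cl)Cl
Why: Acid-catalysed O-benzylation with the trichloroacetimidate avoids base and therefore enolisation of the enone.

**Step 5**
Reactants: 6 (4aS,5S)-5-benzyloxy-4a-methyl-4,4a,5,6,7,8-hexahydronaphthalen-2(3H)-one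
Product: 7 9β-benzyloxy-4,4,10β-trimethyl-Δ5-octalin-3-one
Conditions: KOtBu, tBuOH, rt; MeI
Reagents that add atoms: iodomethane, CI
Why: Deconjugative double α-alkylation of the extended dienolate at C4 installs the gem-dimethyl group and moves the alkene to C5=C6.

**Step 6**
Reactants: 7 9β-benzyloxy-4,4,10β-trimethyl-Δ5-octalin-3-one
Product: 8 9β-benzyloxy-3,3-ethylenedioxy-4,4,10β-trimethyl-Δ5-octalin
Conditions: HOCH2CH2OH, TsOH·H2O (cat.), PhH, reflux, Dean–Stark
Reagents that add atoms: ethylene glycol, OCCO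
Why: Acid-catalysed ketalisation with azeotropic water removal masks the C3 ketone against borane and organometallics, and the alkene cannot move because C4 is quaternary.

**Step 7**
Reactants: 8 9β-benzyloxy-3,3-ethylenedioxy-4,4,10β-trimethyl-Δ5-octalin
Product: 10 9β-benzyloxy-3,3-ethylenedioxy-4,4,10β-trimethyl-5α-decalin-6α-ol, via C6 alkylborane 9 (not isolated)
Conditions: BH3·THF, THF, 0 °C → rt; then NaOH (aq), H2O2, 0 → 40 °C
Reagents that add atoms: hydrogen peroxide, OO
Why: Brown hydroboration–oxidation, in which borane adds syn from the α face (the β face is blocked by the C10 and 4β methyls) with boron on the less substituted C6, so oxidation with retention gives the 5α-H trans-decalin and the 6α-alcohol.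

**Step 8**
Reactants: 10 9β-benzyloxy-3,3-ethylenedioxy-4,4,10β-trimethyl-5α-decalin-6α-ol
Product: 11 9β-benzyloxy-6α-(tert-butyldimethylsilyloxy)-3,3-ethylenedioxy-4,4,10β-trimethyl-5α-decalin
Conditions: TBSOTf, 2,6-lutidine, CH2Cl2, −78 → 0 °C
Reagents that add atoms: tert-butyldimethylsilyl triflate, CC(C)(C)[Si](C)(C)OS(=O)(=O)C(F)(F)F
Why: Silylation with the reactive silyl triflate protects the hindered equatorial alcohol as an ether that cannot be enolised, acylated or displaced in the ring B chemistry.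

**Step 9**
Reactants: 11 9β-benzyloxy-6α-(tert-butyldimethylsilyloxy)-3,3-ethylenedioxy-4,4,10β-trimethyl-5α-decalin
Product: 12 6α-(tert-butyldimethylsilyloxy)-3,3-ethylenedioxy-4,4,10β-trimethyl-5α-decalin-9β-ol
Conditions: H2 (1 atm), Pd/C (10%), EtOAc, rt
Reagents that add atoms: none
Why: Hydrogenolysis removes the benzyl ether at a stage with no alkene, leaving the silyl ether and ketal untouched.

**Step 10**
Reactants: 12 6α-(tert-butyldimethylsilyloxy)-3,3-ethylenedioxy-4,4,10β-trimethyl-5α-decalin-9β-ol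
Product: 13 6α-(tert-butyldimethylsilyloxy)-3,3-ethylenedioxy-4,4,10β-trimethyl-5α-decalin-9-one
Conditions: nPr4N[RuO4] (5 mol%), NMO, 4 Å MS, CH2Cl2, rt
Reagents that add atoms: none
Why: Ley–Griffith oxidation is neutral, so the ketal and silyl ether survive and no stereocentre is touched (C10 is quaternary).

**Step 11**
Reactants: 13 6α-(tert-butyldimethylsilyloxy)-3,3-ethylenedioxy-4,4,10β-trimethyl-5α-decalin-9-one
Product: 15 6α-(tert-butyldimethylsilyloxy)-3,3-ethylenedioxy-4,4,10β-trimethyl-5α-decal-7-en-9-one, via silyl enol ether 14 (not isolated)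
Conditions: LiN(iPr)2 (commercial solution), TMSCl, THF, −78 °C; then Pd(OAc)2, MeCN, rt
Reagents that add atoms: none
Why: Saegusa–Ito oxidation, in which enolisation is possible only toward C8 (C10 is quaternary), so the C7=C8 enone forms with a single regiochemistry.

**Step 12**
Reactants: 15 6α-(tert-butyldimethylsilyloxy)-3,3-ethylenedioxy-4,4,10β-trimethyl-5α-decal-7-en-9-one
Product: 16 6α-(tert-butyldimethylsilyloxy)-3,3-ethylenedioxy-8-iodo-4,4,10β-trimethyl-5α-decal-7-en-9-one
Conditions: I2, pyridine, CH2Cl2, rt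
Reagents that add atoms: iodine, II
Why: Johnson α-iodination, a pyridine conjugate addition, enolate iodination and elimination sequence that places iodine only on the enone α-carbon C8.

**Step 13**
Reactants: 16 6α-(tert-butyldimethylsilyloxy)-3,3-ethylenedioxy-8-iodo-4,4,10β-trimethyl-5α-decal-7-en-9-one
Product: 17 6α-(tert-butyldimethylsilyloxy)-3,3-ethylenedioxy-4,4,8,10β-tetramethyl-5α-decal-7-en-9-one
Conditions: Me4Sn, PdCl2(PhCN)2 (5 mol%), AsPh3, CuI, NMP, 80 °C
Reagents that add atoms: tetramethylstannane, C[Sn](C)(C)C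
Why: Stille cross-coupling of the α-iodoenone installs the C12 methyl on C8 without any enolate chemistry, so the C7=C8 position is fixed.

**Step 14**
Reactants: 17 6α-(tert-butyldimethylsilyloxy)-3,3-ethylenedioxy-4,4,8,10β-tetramethyl-5α-decal-7-en-9-one
Product: 18 6α-(tert-butyldimethylsilyloxy)-3,3-ethylenedioxy-4,4,8,10β-tetramethyl-9α-(trimethylsilylmethyl)-5α-decal-7-en-9β-ol
Conditions: Me3SiCH2Li, CeCl3 (anhydrous), THF, −78 °C; aq. NH4Cl
Reagents that add atoms: (trimethylsilyl)methyllithium, [Li]C[Si](C)(C)C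
Why: 1,2-Addition of the weakly basic organocerium reagent (first half of a Peterson olefination) to the hindered enone from the α face, opposite the C10 methyl; the new C9 configuration is lost in step 15.

**Step 15**
Reactants: 18 6α-(tert-butyldimethylsilyloxy)-3,3-ethylenedioxy-4,4,8,10β-tetramethyl-9α-(trimethylsilylmethyl)-5α-decal-7-en-9β-ol
Product: 19 6α-(tert-butyldimethylsilyloxy)-3,3-ethylenedioxy-5α-drima-7,9(11)-diene
Conditions: KH, THF, 0 °C → rt
Reagents that add atoms: none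
Why: Peterson syn-elimination of the potassium β-silyl alkoxide gives the exocyclic C9=C11 alkene without acid and without a basic ylide.

**Step 16**
Reactants: 19 6α-(tert-butyldimethylsilyloxy)-3,3-ethylenedioxy-5α-drima-7,9(11)-diene
Product: 21 6α-(tert-butyldimethylsilyloxy)-3,3-ethylenedioxy-5α,9α-H-drim-7-en-11-ol, via B-alkyl-9-BBN adduct 20 (not isolated)
Conditions: 9-BBN, THF, 50 °C; then NaOH (aq), H2O2, 0 °C → rt
Reagents that add atoms: hydrogen peroxide, OO
Why: Hydroboration–oxidation in which the bulky borane adds only to the 1,1-disubstituted C9=C11 bond with boron on C11 and hydrogen delivered to C9 from the α face opposite the axial C10 methyl, setting 9α-H with the CH2OH group β (equatorial).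

**Step 17**
Reactants: 21 6α-(tert-butyldimethylsilyloxy)-3,3-ethylenedioxy-5α,9α-H-drim-7-en-11-ol; 22 umbelliferone (7-hydroxy-2H-chromen-2-one)
Product: 23 7-{[6α-(tert-butyldimethylsilyloxy)-3,3-ethylenedioxy-5α,9α-H-drim-7-en-11-yl]oxy}-2H-chromen-2-one
Conditions: PPh3, DIAD, THF, 0 °C → rt
Reagents that add atoms: none
Why: Mitsunobu etherification, in which the acidic phenol (pKa about 8) displaces the oxyphosphonium of the primary alcohol at C11, a carbon that is not a stereocentre.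

**Step 18**
Reactants: 23 7-{[6α-(tert-butyldimethylsilyloxy)-3,3-ethylenedioxy-5α,9α-H-drim-7-en-11-yl]oxy}-2H-chromen-2-one
Product: 24 7-{[6α-(tert-butyldimethylsilyloxy)-3-oxo-5α,9α-H-drim-7-en-11-yl]oxy}-2H-chromen-2-one
Conditions: PPTS (cat.), acetone/H2O, 50 °C
Reagents that add atoms: water, O
Why: Mild acid-catalysed ketal hydrolysis, helped by relief of strain next to the gem-dimethyl carbon, frees the C3 ketone while the allylic oxygen is still a non-ionising silyl ether.

**Step 19**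
Reactants: 24 7-{[6α-(tert-butyldimethylsilyloxy)-3-oxo-5α,9α-H-drim-7-en-11-yl]oxy}-2H-chromen-2-one
Product: 25 7-{[6α-hydroxy-3-oxo-5α,9α-H-drim-7-en-11-yl]oxy}-2H-chromen-2-one
Conditions: HF·pyridine, pyridine, THF, 0 °C → rt
Reagents that add atoms: none
Why: Buffered fluoride desilylation cleaves the Si–O bond without ionising the allylic alcohol or opening the coumarin lactone.

**Step 20**
Reactants: 25 7-{[6α-hydroxy-3-oxo-5α,9α-H-drim-7-en-11-yl]oxy}-2H-chromen-2-one
Product: 26 7-{[(1S,4S,4aR,8aR)-4-acetoxy-2,5,5,8a-tetramethyl-6-oxo-1,4,4a,5,6,7,8,8a-octahydronaphthalen-1-yl]methoxy}-2H-chromen-2-one (CNP0140705.1)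
Conditions: Ac2O, DMAP (cat.), pyridine, rt
Reagents that add atoms: acetic anhydride, CC(=O)OC(C)=O
Why: DMAP-catalysed acetylation of the 6α-alcohol with retention at C6 completes the target without touching the ketone, alkene or lactone.

**Compound list**
1 | 2-methylcyclohexane-1,3-dione | CC1C(=O)CCCC1=O | starting material
2 | methyl vinyl ketone | CC(=O)C=C | starting material
3 | 2-methyl-2-(3-oxobutyl)cyclohexane-1,3-dione | CC(=O)CCC1(C)C(=O)CCCC1=O | intermediate
4 | (S)-Wieland–Miescher ketone, (8aS)-8a-methyl-3,4,8,8a-tetrahydronaphthalene-1,6(2H,7H)-dione | C[C@]12CCC(=O)C=C1CCCC2=O | intermediate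
5 | (4aS,5S)-5-hydroxy-4a-methyl-4,4a,5,6,7,8-hexahydronaphthalen-2(3H)-one (9β-OH) | C[C@]12CCC(=O)C=C1CCC[C@@H]2O | intermediate
6 | (4aS,5S)-5-benzyloxy-4a-methyl-4,4a,5,6,7,8-hexahydronaphthalen-2(3H)-one | C[C@]12CCC(=O)C=C1CCC[C@@H]2OCc1ccccc1 | intermediate
7 | 9β-benzyloxy-4,4,10β-trimethyl-Δ5-octalin-3-one | C[C@]12CCC(=O)C(C)(C)C1=CCC[C@@H]2OCc1ccccc1 | intermediate
8 | 9β-benzyloxy-3,3-ethylenedioxy-4,4,10β-trimethyl-Δ5-octalin | C[C@]12CCC3(OCCO3)C(C)(C)C1=CCC[C@@H]2OCc1ccccc1 | intermediate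
9 | C6 alkylborane (6α-BH2, 5α-H) of 8 | B[C@H]1CC[C@H](OCc2ccccc2)[C@@]2(C)CCC3(OCCO3)C(C)(C)[C@H]12 | intermediate (not isolated)
10 | 9β-benzyloxy-3,3-ethylenedioxy-4,4,10β-trimethyl-5α-decalin-6α-ol | O[C@H]1CC[C@H](OCc2ccccc2)[C@@]2(C)CCC3(OCCO3)C(C)(C)[C@H]12 | intermediate
11 | 9β-benzyloxy-6α-(tert-butyldimethylsilyloxy)-3,3-ethylenedioxy-4,4,10β-trimethyl-5α-decalin | CC(C)(C)[Si](C)(C)O[C@H]1CC[C@H](OCc2ccccc2)[C@@]2(C)CCC3(OCCO3)C(C)(C)[C@H]12 | intermediate
12 | 6α-(tert-butyldimethylsilyloxy)-3,3-ethylenedioxy-4,4,10β-trimethyl-5α-decalin-9β-ol | CC(C)(C)[Si](C)(C)O[C@H]1CC[C@H](O)[C@@]2(C)CCC3(OCCO3)C(C)(C)[C@H]12 | intermediate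
13 | 6α-(tert-butyldimethylsilyloxy)-3,3-ethylenedioxy-4,4,10β-trimethyl-5α-decalin-9-one | CC(C)(C)[Si](C)(C)O[C@H]1CCC(=O)[C@@]2(C)CCC3(OCCO3)C(C)(C)[C@H]12 | intermediate
14 | 9-trimethylsilyloxy-Δ8 silyl enol ether of 13 | CC(C)(C)[Si](C)(C)O[C@H]1CC=C(O[Si](C)(C)C)[C@@]2(C)CCC3(OCCO3)C(C)(C)[C@H]12 | intermediate (not isolated)
15 | 6α-(tert-butyldimethylsilyloxy)-3,3-ethylenedioxy-4,4,10β-trimethyl-5α-decal-7-en-9-one | CC(C)(C)[Si](C)(C)O[C@H]1C=CC(=O)[C@@]2(C)CCC3(OCCO3)C(C)(C)[C@H]12 | intermediate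
16 | 6α-(tert-butyldimethylsilyloxy)-3,3-ethylenedioxy-8-iodo-4,4,10β-trimethyl-5α-decal-7-en-9-one | CC(C)(C)[Si](C)(C)O[C@H]1C=C(I)C(=O)[C@@]2(C)CCC3(OCCO3)C(C)(C)[C@H]12 | intermediate
17 | 6α-(tert-butyldimethylsilyloxy)-3,3-ethylenedioxy-4,4,8,10β-tetramethyl-5α-decal-7-en-9-one | CC(C)(C)[Si](C)(C)O[C@H]1C=C(C)C(=O)[C@@]2(C)CCC3(OCCO3)C(C)(C)[C@H]12 | intermediate
18 | 6α-(tert-butyldimethylsilyloxy)-3,3-ethylenedioxy-4,4,8,10β-tetramethyl-9α-(trimethylsilylmethyl)-5α-decal-7-en-9β-ol | CC(C)(C)[Si](C)(C)O[C@H]1C=C(C)[C@](C[Si](C)(C)C)(O)[C@@]2(C)CCC3(OCCO3)C(C)(C)[C@H]12 | intermediate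
19 | 6α-(tert-butyldimethylsilyloxy)-3,3-ethylenedioxy-5α-drima-7,9(11)-diene | CC(C)(C)[Si](C)(C)O[C@H]1C=C(C)C(=C)[C@@]2(C)CCC3(OCCO3)C(C)(C)[C@H]12 | intermediate
20 | B-(C11)-alkyl-9-borabicyclo[3.3.1]nonane adduct of 19 (9α-H) | CC(C)(C)[Si](C)(C)O[C@H]1C=C(C)[C@H](CB2C3CCCC2CCC3)[C@@]2(C)CCC3(OCCO3)C(C)(C)[C@H]12 | intermediate (not isolated)
21 | 6α-(tert-butyldimethylsilyloxy)-3,3-ethylenedioxy-5α,9α-H-drim-7-en-11-ol | CC(C)(C)[Si](C)(C)O[C@H]1C=C(C)[C@H](CO)[C@@]2(C)CCC3(OCCO3)C(C)(C)[C@H]12 | intermediate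
22 | umbelliferone (7-hydroxy-2H-chromen-2-one) | O=c1ccc2ccc(O)cc2o1 | starting material
23 | 7-{[6α-(tert-butyldimethylsilyloxy)-3,3-ethylenedioxy-5α,9α-H-drim-7-en-11-yl]oxy}-2H-chromen-2-one | CC(C)(C)[Si](C)(C)O[C@H]1C=C(C)[C@H](COc2ccc3ccc(=O)oc3c2)[C@@]2(C)CCC3(OCCO3)C(C)(C)[C@H]12 | intermediate
24 | 7-{[6α-(tert-butyldimethylsilyloxy)-3-oxo-5α,9α-H-drim-7-en-11-yl]oxy}-2H-chromen-2-one | CC(C)(C)[Si](C)(C)O[C@H]1C=C(C)[C@H](COc2ccc3ccc(=O)oc3c2)[C@@]2(C)CCC(=O)C(C)(C)[C@H]12 | intermediate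
25 | 7-{[6α-hydroxy-3-oxo-5α,9α-H-drim-7-en-11-yl]oxy}-2H-chromen-2-one | O[C@H]1C=C(C)[C@H](COc2ccc3ccc(=O)oc3c2)[C@@]2(C)CCC(=O)C(C)(C)[C@H]12 | intermediate
26 | 7-{[(1S,4S,4aR,8aR)-4-acetoxy-2,5,5,8a-tetramethyl-6-oxo-1,4,4a,5,6,7,8,8a-octahydronaphthalen-1-yl]methoxy}-2H-chromen-2-one | CC(=O)O[C@H]1C=C(C)[C@H](COc2ccc3ccc(=O)oc3c2)[C@@]2(C)CCC(=O)C(C)(C)[C@H]12 | target

**Totals**
Total step count: 20. Longest linear sequence: 20 steps (1 and 2 to 26; umbelliferone 22 enters at step 17).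

**Three steps most likely to fail**

Step 12 (α-iodination; the β-carbon C7 that pyridine must attack is flanked by the silyloxy-bearing C6). The fallback sets out from ketone 13 and comes back at enone 17, replacing steps 11–13. The lithium enolate of 13 (LiN(iPr)2, THF, −78 °C) is methylated with MeI to give the 8-methyl ketone F1. Its enolate is then selenenylated with PhSeBr to give the α-phenylseleno ketone F2. Oxidation (H2O2, pyridine, CH2Cl2, 0 °C) and syn-elimination of the selenoxide toward the ring CH2 at C7 gives 17.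

Step 16 (hydroboration of the conjugated diene; the hindered C9=C11 bond may react slowly or with imperfect regio- or face selectivity). The fallback sets out from enone 17 and comes back at alcohol 21, replacing steps 14–16. Corey–Chaykovsky methylene transfer (Me3SI, KN(SiMe3)2, THF, −10 °C → rt) to the C9 carbonyl gives the spiro-epoxide F3. Meinwald rearrangement with MgBr2·OEt2 in CH2Cl2 at −20 °C (opening at the allylic C9, then 1,2-hydride shift) gives the β,γ-unsaturated aldehyde F4 with the formyl group in the equatorial β position. Immediate reduction with NaBH4/CeCl3·7H2O in MeOH at −20 °C gives 21.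

Step 17 (Mitsunobu at a primary carbon that is β-branched and next to the quaternary C10). The fallback sets out from alcohol 21 and comes back at ether 23. The alcohol is converted with MsCl and Et3N in CH2Cl2 at 0 °C into the C11 mesylate F5. F5 is displaced by the caesium salt of umbelliferone 22 (Cs2CO3, DMF, 70 °C) in a Williamson etherification; this phenoxide is a good nucleophile and a weak base, which limits elimination to diene 19.

**Further compounds**
F1 | step 12 | 6α-(tert-butyldimethylsilyloxy)-3,3-ethylenedioxy-4,4,8,10β-tetramethyl-5α-decalin-9-one (C8 epimer mixture) | CC(C)(C)[Si](C)(C)O[C@H]1CC(C)C(=O)[C@@]2(C)CCC3(OCCO3)C(C)(C)[C@H]12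
F2 | step 12 | 6α-(tert-butyldimethylsilyloxy)-3,3-ethylenedioxy-4,4,8,10β-tetramethyl-8-(phenylselanyl)-5α-decalin-9-one (C8 epimer mixture) | CC(C)(C)[Si](C)(C)O[C@H]1CC(C)([Se]c3ccccc3)C(=O)[C@@]2(C)CCC3(OCCO3)C(C)(C)[C@H]12
F3 | step 16 | 9,11-epoxide (spiro-oxirane at C9, oxygen β) of 6α-(tert-butyldimethylsilyloxy)-3,3-ethylenedioxy-5α-drim-7-ene | CC(C)(C)[Si](C)(C)O[C@H]1C=C(C)[C@@]3(CO3)[C@@]2(C)CCC3(OCCO3)C(C)(C)[C@H]12
F4 | step 16 | 6α-(tert-butyldimethylsilyloxy)-3,3-ethylenedioxy-5α,9α-H-drim-7-en-11-al | CC(C)(C)[Si](C)(C)O[C@H]1C=C(C)[C@H](C=O)[C@@]2(C)CCC3(OCCO3)C(C)(C)[C@H]12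
F5 | step 17 | 6α-(tert-butyldimethylsilyloxy)-3,3-ethylenedioxy-5α,9α-H-drim-7-en-11-yl methanesulfonate | CC(C)(C)[Si](C)(C)O[C@H]1C=C(C)[C@H](COS(C)(=O)=O)[C@@]2(C)CCC3(OCCO3)C(C)(C)[C@H]12
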